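## Analysis of the target

The target (24) is a linear tridepside: three benzoic acid units joined by two aryl ester bonds. The carbonyl of ring A esterifies O-4 of ring B, the carbonyl of ring B esterifies O-4 of ring C, and ring C ends in a free carboxylic acid. With each ring numbered from its carbonyl-bearing carbon C1, ring A is 3,4-dihydroxy-6-methoxy-2-methyl substituted (its only C–H is at C5). Rings B and C are both 2-hydroxy-6-methyl-4-oxy substituted, the orsellinate pattern. There is no stereocentre, so the problem is purely one of regiochemistry and of joining three acids in the right order. The sensitive groups are the two depside esters (solvolysis and acyl migration under base), the catechol of ring A (oxidation in air above neutral pH) and the ortho-hydroxy acid of ring C (decarboxylation on heating). The difficulty lies in ring A, whose carbonyl sits between a methyl and a methoxy group and is a hindered acyl donor, and in rings B and C, which in a conventional assembly each need their 2-OH and 4-OH told apart. The strategy rests on one feature: in rings B and C the hydroxyl is at C2, ortho to C1, while the other ortho position C6 carries a methyl group, and in ring A both ortho positions are occupied (C2 methyl, C6 methoxy). A carbonyl-directed ortho C–H oxygenation can therefore only strike C2 of ring B and C2 of ring C, so these two C–O bonds can be made last on a tridepside built from plain 4-oxy-2-methylbenzoates.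

## Retrosynthetic reasoning

**24 back to 22.** The last operations only unmask functional groups: the two O–acetyl bonds on ring A (24 from 23) and the O–alkyl bond of the trichloroethyl ester on ring C (23 from 22). They come last because the free catechol and the free ortho-hydroxy acid are the most fragile functions. The two removals differ in kind (reductive fragmentation and mild solvolysis of unhindered acetates), and neither should touch the two depside esters, whose carbonyls are 2,6-disubstituted.

**22 back to 20 (key disconnection).** The C2–O bonds of ring B and ring C are cut. Each lies ortho to a benzoate carbonyl whose other ortho position is methyl-blocked, and ring A offers no ortho C–H, so the substrate itself defines the two sites. What is gained is that 20 contains no orsellinate hydroxyls: rings B and C become the same monohydroxy monomer and no 2-OH/4-OH differentiation is needed. The forward reaction has to oxygenate two C–H bonds in one operation under acidic, oxidising conditions. This dictates the protecting groups in 20: acetates that make the catechol of ring A electron-poor, and an acid- and oxidant-stable ester on ring C.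

**20 back to 11 and 18.** The ester between the ring A carbonyl and O-4 of ring B is cut. This is the most hindered acyl transfer, so it is made with the fully activated acyl chloride 19 and placed late, where the longest branch (ring A) meets the finished B–C unit. The forward step must acylate the single free phenol of 18 without transferring an acetyl group from ring A.

**18 back to 16 and 14, and these to 12 and 13.** The ester between the ring B carbonyl and O-4 of ring C is cut. Both halves come from 12: once as the silyl-protected acid 16, once as the trichloroethyl ester 14 made with 13. The silyl ether leaves with fluoride (17 to 18) without disturbing either ester. The trichloroethyl ester survives the acid and oxidant of the key step and leaves reductively at the end.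

**11 back to 7.** Ring A is adjusted by functional group changes only: acetates from phenols (11 from 9), phenols from benzyl ethers (9 from 8), acid from aldehyde (8 from 7). Benzyl ethers are needed while the ring must be electron-rich for the formylation, and acetates are needed once it must resist oxidation. The exchange is done before any fragment derived from 13 is attached, because hydrogenolysis would endanger C–Cl bonds.

**7 back to 5.** The bond between ring A C1 and its carbonyl carbon is cut. In 5 the position para to one benzyloxy group and ortho to the methoxy group is the most nucleophilic one, so an electrophilic formylation should place the carbon there, between methyl and methoxy.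

**5 back to 1.** The catechol C–O bond next to the methyl group is cut: this oxygen replaces the formyl group of 2 by oxidative aryl migration (4 from 2). The formyl group of 1 thus marks the position of a future hydroxyl. Its 4-OH becomes the methoxy group of ring A (2 from 1) and its 2-OH the second catechol oxygen. Compound 1 is chosen because it already holds the methyl group and two oxygens in the required relationship.

## Alternatives that were turned down

**Alternative 1: ring A built saturated by Michael–Dieckmann and aromatised late.**
- Disconnection: ring A is opened at C1–C2 and C4–C5 into tert-butyl acetoacetate (A1) and ethyl (Z)-2-(benzyloxy)but-2-enoate (A2).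
- Forward key step: with NaOEt the enolate of A1 adds to the β-carbon of A2, and the methyl ketone enolate then closes onto the ethyl ester. This gives the cyclohexane-1,3-dione A3 as a diastereomer mixture, which does not matter because aromatisation erases all stereocentres.
- For: every substituent of ring A is fixed by connectivity. No directing effect has to be trusted, which makes it stronger on that point than the formylation of the chosen route.
- Against: A2 is a β-substituted, donor-deactivated acceptor. A3 needs a dehydrogenation to become aromatic, while loss of benzyl alcohol across C2–C3 would aromatise it without oxidation and delete the C3 oxygen. The two new phenols must then be told apart, and the chelated C6–OH is the one to be methylated. Only ring A is solved; rings B and C would still need differentiated orsellinate units.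
- Comparison: more steps overall. The chosen route makes ring A from 1 by classical aromatic chemistry and removes the hydroxyl differentiation in rings B and C altogether.

**Alternative 2: squarate ring expansion to the pentasubstituted ring A.**
- Disconnection: the ring A C1–C6 bond, traced to the racemic 4-alkenyl-4-silyloxycyclobutenone A4.
- Forward key step: heating A4 opens the four-membered ring to a dienylketene. A 6π electrocyclisation joins the ketene carbon to the ester-bearing alkene carbon, and tautomerisation gives the phenol A5.
- For: all five substituents are placed by construction under neutral thermal conditions. The three oxygens arrive differentiated (free C6–OH, isopropyl ether at C4, silyl ether at C3), which is better than the benzyl-to-acetyl exchange needed here.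
- Against: A4 requires adding an ester-bearing alkenyllithium, prone to self-condensation, to a semisquarate that is itself several steps from squaric acid. The C6–OH of A5 is hydrogen-bonded to the ester and sluggish to methylate. Cleaving the isopropyl ether with a boron or aluminium halide would threaten the methoxy group ortho to the carbonyl. Rings B and C are again not addressed.
- Comparison: longer and specialised for one ring. The chosen route spends its risk on a single late step that completes two rings at once.

**Alternative 3: Diels–Alder benzannulation of ring B on a ring C ynoate.**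
- Disconnection: ring B C1–C2 and C5–C6, leading to the ring C aryl but-2-ynoate A6 and 1-methoxy-1,3-bis(trimethylsilyloxy)buta-1,3-diene A7 (used as a ketene acetal isomer mixture).
- Forward key step: A7 adds thermally across the triple bond of A6, and acidic work-up eliminates methanol and aromatises the adduct to the resorcinol A8.
- For: ring B arrives with both hydroxyls and with the depside bond to ring C already in place. It avoids a C–H oxygenation directed by a weakly coordinating aryl ester, the weakest point of the chosen route, so it is stronger there.
- Against: a β-methyl ynoate is a sluggish dienophile, and the heating it needs competes with desilylation of A7 and with Michael-type addition that does not close the ring. Ring C must be a differentiated orsellinate (silyl at O-2, benzyl ester, O-4 acylated). Ring A must still be made and attached, so the hindered acylation remains.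
- Comparison: similar or higher step count with ring A unsolved. The chosen route takes rings B and C from one cheap monomer with no phenol differentiation.

Key step: step 13

## Route

Remark: each ring is numbered from its carbonyl-bearing carbon (C1). The target has no stereocentre, so no step has to set or preserve configuration.

Step 1
Reactants: 1 2,4-dihydroxy-6-methylbenzaldehyde
Product: 2 2-hydroxy-4-methoxy-6-methylbenzaldehyde
Conditions: MeI (1.05 equiv), K2CO3 (1.0 equiv), acetone, rt
Reagents that add atoms: iodomethane, CI
Why: Williamson ether synthesis; the 4-OH is the more acidic and freely accessible phenol, whereas the 2-OH is held in a hydrogen bond to the formyl oxygen, so one equivalent of base and MeI should alkylate O-4 selectively.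

Step 2
Reactants: 2 2-hydroxy-4-methoxy-6-methylbenzaldehyde
Product: 4 5-methoxy-3-methylbenzene-1,2-diol, via aryl formate 3 (not isolated)
Conditions: 30% aq. H2O2 (1.2 equiv), NaOH (1.1 equiv), H2O/THF, 0 °C to rt, N2; then aq. HCl
Reagents that add atoms: hydrogen peroxide, OO
Why: Dakin oxidation; hydroperoxide adds to the formyl group, the electron-rich ortho-hydroxyaryl group migrates to oxygen to give formate 3, and this is saponified in the same flask; exclusion of air and prompt acidification protect the catechol.

Step 3
Reactants: 4 5-methoxy-3-methylbenzene-1,2-diol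
Product: 5 1,2-bis(benzyloxy)-5-methoxy-3-methylbenzene
Conditions: BnBr (2.3 equiv), K2CO3 (3 equiv), DMF, rt to 50 °C, N2
Reagents that add atoms: benzyl bromide, BrCc1ccccc1
Why: Twofold Williamson etherification; benzyl ethers stabilise the catechol and keep the ring electron-rich for the electrophilic formylation that follows.

Step 4
Reactants: 5 1,2-bis(benzyloxy)-5-methoxy-3-methylbenzene
Product: 7 3,4-bis(benzyloxy)-6-methoxy-2-methylbenzaldehyde, via iminium chloride 6 (not isolated)
Conditions: POCl3 (1.5 equiv), DMF, 0 °C to 70 °C; then aq. NaOAc
Reagents that add atoms: N,N-dimethylformamide, CN(C)C=O (formyl carbon); water, O (carbonyl oxygen)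
Why: Vilsmeier–Haack formylation; C4 of 5 is ortho to the methoxy group and para to the C1 benzyloxy group, the reactive site of a 1,2,4-trialkoxybenzene, whereas C6 lies between two alkoxy groups and is disfavoured, in line with formylation of orcinol ethers next to the methyl group.

Step 5
Reactants: 7 3,4-bis(benzyloxy)-6-methoxy-2-methylbenzaldehyde
Product: 8 3,4-bis(benzyloxy)-6-methoxy-2-methylbenzoic acid
Conditions: NaClO2, NaH2PO4, 2-methyl-2-butene (10 equiv), t-BuOH/THF/H2O, rt
Reagents that add atoms: sodium chlorite, [Na+].[O-]Cl=O
Why: Pinnick oxidation; chlorous acid oxidises even hindered aryl aldehydes, and the alkene scavenges hypochlorous acid so that the electron-rich ring is not chlorinated.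

Step 6
Reactants: 8 3,4-bis(benzyloxy)-6-methoxy-2-methylbenzoic acid
Product: 9 3,4-dihydroxy-6-methoxy-2-methylbenzoic acid
Conditions: H2 (1 atm), 10% Pd/C, EtOAc/EtOH, rt
Reagents that add atoms: none
Why: Hydrogenolysis of the two benzylic C–O bonds; it is done at this stage because no C–Cl bond is yet in the molecule, and the acid and the aryl methyl ether are inert.

Step 7
Reactants: 9 3,4-dihydroxy-6-methoxy-2-methylbenzoic acid
Product: 11 3,4-diacetoxy-6-methoxy-2-methylbenzoic acid, via mixed acetic anhydride 10 (not isolated)
Conditions: Ac2O (4 equiv), pyridine, 0 °C to rt; then H2O/THF, rt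
Reagents that add atoms: acetic anhydride, CC(=O)OC(C)=O
Why: Acetylation of both phenols; the carboxyl group is converted to the mixed anhydride 10, which water cleaves at the unhindered acetyl carbonyl on quenching, returning the acid; the acetates lower the electron density of ring A for the oxidative key step.

Step 8
Reactants: 12 4-hydroxy-2-methylbenzoic acid; 13 2,2,2-trichloroethanol
Product: 14 2,2,2-trichloroethyl 4-hydroxy-2-methylbenzoate
Conditions: 13 (5 equiv), TsOH·H2O (0.1 equiv), toluene, reflux, Dean–Stark
Reagents that add atoms: none
Why: Fischer esterification driven by azeotropic removal of water; the phenol is not acylated under acid catalysis, so no protection is needed.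

Step 9
Reactants: 12 4-hydroxy-2-methylbenzoic acid
Product: 16 4-(tert-butyldimethylsilyloxy)-2-methylbenzoic acid, via silyl ester 15 (not isolated)
Conditions: TBSCl (2.3 equiv), imidazole (5 equiv), DMF, rt; then AcOH/THF/H2O (3:1:1), rt
Reagents that add atoms: tert-butyldimethylsilyl chloride, CC(C)(C)[Si](C)(C)Cl
Why: Silylation of phenol and acid followed by selective hydrolysis of the far more labile silyl ester; the aryl silyl ether withstands dilute acetic acid.

Step 10
Reactants: 16 4-(tert-butyldimethylsilyloxy)-2-methylbenzoic acid; 14 2,2,2-trichloroethyl 4-hydroxy-2-methylbenzoate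
Product: 17 2,2,2-trichloroethyl 4-{[4-(tert-butyldimethylsilyloxy)-2-methylbenzoyl]oxy}-2-methylbenzoate
Conditions: EDC·HCl (1.3 equiv), DMAP (0.2 equiv), CH2Cl2, 0 °C to rt
Reagents that add atoms: none
Why: Steglich esterification; the acid carries only one ortho substituent, so carbodiimide activation with DMAP as acyl-transfer catalyst is sufficient to acylate the phenol of 14.

Step 11
Reactants: 17 2,2,2-trichloroethyl 4-{[4-(tert-butyldimethylsilyloxy)-2-methylbenzoyl]oxy}-2-methylbenzoate
Product: 18 2,2,2-trichloroethyl 4-[(4-hydroxy-2-methylbenzoyl)oxy]-2-methylbenzoate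
Conditions: KHF2 (2.5 equiv), MeOH/THF, rt
Reagents that add atoms: none
Why: Fluoride-mediated cleavage of the aryl silyl ether; the weakly acidic bifluoride leaves the aryl ester and the trichloroethyl ester intact, which unbuffered fluoride might attack.

Step 12
Reactants: 11 3,4-diacetoxy-6-methoxy-2-methylbenzoic acid; 18 2,2,2-trichloroethyl 4-[(4-hydroxy-2-methylbenzoyl)oxy]-2-methylbenzoate
Product: 20 2,2,2-trichloroethyl 4-({4-[(3,4-diacetoxy-6-methoxy-2-methylbenzoyl)oxy]-2-methylbenzoyl}oxy)-2-methylbenzoate, via acid chloride 19 (not isolated)
Conditions: (COCl)2 (1.5 equiv), DMF (cat.), CH2Cl2, 0 °C to rt, evaporate; then 18, Et3N (1.5 equiv), DMAP (0.1 equiv), CH2Cl2, 0 °C to rt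
Reagents that add atoms: none
Why: Acid chloride formation followed by DMAP-catalysed acylation of the only free phenol; the chloride is needed because the carbonyl of 11 is flanked by methyl and methoxy groups, and it is far more electrophilic than the aryl acetates, so acetyl transfer should stay minor at low temperature.

Step 13
Reactants: 20 2,2,2-trichloroethyl 4-({4-[(3,4-diacetoxy-6-methoxy-2-methylbenzoyl)oxy]-2-methylbenzoyl}oxy)-2-methylbenzoate
Product: 22 2,2,2-trichloroethyl 4-({4-[(3,4-diacetoxy-6-methoxy-2-methylbenzoyl)oxy]-2-hydroxy-6-methylbenzoyl}oxy)-2-hydroxy-6-methylbenzoate, via bis(trifluoroacetate) 21 (not isolated)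
Conditions: [RuCl2(p-cymene)]2 (5 mol%), K2S2O8 (3 equiv), CF3CO2H/(CF3CO)2O (3:1), 80 °C; then H2O, rt
Reagents that add atoms: trifluoroacetic acid, OC(=O)C(F)(F)F (its carboxylate oxygen becomes each new phenolic oxygen)
Why: In CF3CO2H/(CF3CO)2O the precatalyst gives an electrophilic divalent ruthenium trifluoroacetate, which is bound by the carbonyl oxygen of the ring C ester and of the ring B ester; carboxylate-assisted metalation of the one free ortho C–H then forms a five-membered ruthenacycle on each ring in turn. K2S2O8 oxidises the metallacycle to a tetravalent ruthenium trifluoroacetate, C–O reductive elimination releases the aryl trifluoroacetate and returns divalent ruthenium, and after two such cycles 21 is hydrolysed to 22 on aqueous work-up. The closest known reaction is the ruthenium-catalysed, ester-directed ortho-hydroxylation of alkyl benzoates with persulfate in this medium, applied here twice in one molecule and once with an aryl ester as director. No ring is closed and no stereocentre is created. The step needs site selectivity, and the substrate secures it: C6 of rings B and C is methyl-blocked, the ring A carbonyl has no ortho C–H, and the alternative six-membered chelates towards the O-aryl positions are less favourable than the five-membered ones. It also needs chemoselectivity: the two acetates make ring A electron-poor enough to resist the oxidant, and each new phenol stays masked as its trifluoroacetate until work-up, which prevents over-oxidation.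

Step 14
Reactants: 22 2,2,2-trichloroethyl 4-({4-[(3,4-diacetoxy-6-methoxy-2-methylbenzoyl)oxy]-2-hydroxy-6-methylbenzoyl}oxy)-2-hydroxy-6-methylbenzoate
Product: 23 4-({4-[(3,4-diacetoxy-6-methoxy-2-methylbenzoyl)oxy]-2-hydroxy-6-methylbenzoyl}oxy)-2-hydroxy-6-methylbenzoic acid
Conditions: Zn dust (15 equiv), AcOH/THF (1:1), rt
Reagents that add atoms: none
Why: Reductive fragmentation of the trichloroethyl ester; zinc inserts into a C–Cl bond and β-elimination expels the carboxylate together with 1,1-dichloroethene, while aryl esters, acetates and phenols are inert to Zn/AcOH.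

Step 15
Reactants: 23 4-({4-[(3,4-diacetoxy-6-methoxy-2-methylbenzoyl)oxy]-2-hydroxy-6-methylbenzoyl}oxy)-2-hydroxy-6-methylbenzoic acid
Product: 24 4-({4-[(3,4-dihydroxy-6-methoxy-2-methylbenzoyl)oxy]-2-hydroxy-6-methylbenzoyl}oxy)-2-hydroxy-6-methylbenzoic acid
Conditions: NH4OAc (10 equiv), MeOH/H2O (4:1), rt, N2
Reagents that add atoms: none
Why: Ammonium acetate-mediated methanolysis of aryl acetates at neutral pH; the acetyl carbonyls are unhindered, whereas both depside carbonyls are 2,6-disubstituted benzoates and should react far more slowly, and exclusion of air protects the liberated catechol.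

## Compound list

1 | 2,4-dihydroxy-6-methylbenzaldehyde | Cc1cc(O)cc(O)c1C=O | starting material
2 | 2-hydroxy-4-methoxy-6-methylbenzaldehyde | COc1cc(C)c(C=O)c(O)c1 | intermediate
3 | 2-hydroxy-4-methoxy-6-methylphenyl formate | COc1cc(C)c(OC=O)c(O)c1 | intermediate (not isolated)
4 | 5-methoxy-3-methylbenzene-1,2-diol | COc1cc(C)c(O)c(O)c1 | intermediate
5 | 1,2-bis(benzyloxy)-5-methoxy-3-methylbenzene | COc1cc(C)c(OCc2ccccc2)c(OCc2ccccc2)c1 | intermediate
6 | N-{[3,4-bis(benzyloxy)-6-methoxy-2-methylphenyl]methylidene}-N-methylmethanaminium chloride | COc1cc(OCc2ccccc2)c(OCc2ccccc2)c(C)c1C=[N+](C)C.[Cl-] | intermediate (not isolated)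
7 | 3,4-bis(benzyloxy)-6-methoxy-2-methylbenzaldehyde | COc1cc(OCc2ccccc2)c(OCc2ccccc2)c(C)c1C=O | intermediate
8 | 3,4-bis(benzyloxy)-6-methoxy-2-methylbenzoic acid | COc1cc(OCc2ccccc2)c(OCc2ccccc2)c(C)c1C(=O)O | intermediate
9 | 3,4-dihydroxy-6-methoxy-2-methylbenzoic acid | COc1cc(O)c(O)c(C)c1C(=O)O | intermediate
10 | acetic 3,4-diacetoxy-6-methoxy-2-methylbenzoic anhydride | COc1cc(OC(C)=O)c(OC(C)=O)c(C)c1C(=O)OC(C)=O | intermediate (not isolated)
11 | 3,4-diacetoxy-6-methoxy-2-methylbenzoic acid | COc1cc(OC(C)=O)c(OC(C)=O)c(C)c1C(=O)O | intermediate
12 | 4-hydroxy-2-methylbenzoic acid | Cc1cc(O)ccc1C(=O)O | starting material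
13 | 2,2,2-trichloroethanol | OCC(Cl)(Cl)Cl | starting material
14 | 2,2,2-trichloroethyl 4-hydroxy-2-methylbenzoate | Cc1cc(O)ccc1C(=O)OCC(Cl)(Cl)Cl | intermediate
15 | tert-butyldimethylsilyl 4-(tert-butyldimethylsilyloxy)-2-methylbenzoate | Cc1cc(O[Si](C)(C)C(C)(C)C)ccc1C(=O)O[Si](C)(C)C(C)(C)C | intermediate (not isolated)
16 | 4-(tert-butyldimethylsilyloxy)-2-methylbenzoic acid | Cc1cc(O[Si](C)(C)C(C)(C)C)ccc1C(=O)O | intermediate
17 | 2,2,2-trichloroethyl 4-{[4-(tert-butyldimethylsilyloxy)-2-methylbenzoyl]oxy}-2-methylbenzoate | Cc1cc(O[Si](C)(C)C(C)(C)C)ccc1C(=O)Oc1ccc(C(=O)OCC(Cl)(Cl)Cl)c(C)c1 | intermediate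
18 | 2,2,2-trichloroethyl 4-[(4-hydroxy-2-methylbenzoyl)oxy]-2-methylbenzoate | Cc1cc(O)ccc1C(=O)Oc1ccc(C(=O)OCC(Cl)(Cl)Cl)c(C)c1 | intermediate
19 | 3,4-diacetoxy-6-methoxy-2-methylbenzoyl chloride | COc1cc(OC(C)=O)c(OC(C)=O)c(C)c1C(=O)Cl | intermediate (not isolated)
20 | 2,2,2-trichloroethyl 4-({4-[(3,4-diacetoxy-6-methoxy-2-methylbenzoyl)oxy]-2-methylbenzoyl}oxy)-2-methylbenzoate | COc1cc(OC(C)=O)c(OC(C)=O)c(C)c1C(=O)Oc1ccc(C(=O)Oc2ccc(C(=O)OCC(Cl)(Cl)Cl)c(C)c2)c(C)c1 | intermediate
21 | 2,2,2-trichloroethyl 4-({4-[(3,4-diacetoxy-6-methoxy-2-methylbenzoyl)oxy]-2-methyl-6-(trifluoroacetoxy)benzoyl}oxy)-2-methyl-6-(trifluoroacetoxy)benzoate | COc1cc(OC(C)=O)c(OC(C)=O)c(C)c1C(=O)Oc1cc(C)c(C(=O)Oc2cc(C)c(C(=O)OCC(Cl)(Cl)Cl)c(OC(=O)C(F)(F)F)c2)c(OC(=O)C(F)(F)F)c1 | intermediate (not isolated)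
22 | 2,2,2-trichloroethyl 4-({4-[(3,4-diacetoxy-6-methoxy-2-methylbenzoyl)oxy]-2-hydroxy-6-methylbenzoyl}oxy)-2-hydroxy-6-methylbenzoate | COc1cc(OC(C)=O)c(OC(C)=O)c(C)c1C(=O)Oc1cc(C)c(C(=O)Oc2cc(C)c(C(=O)OCC(Cl)(Cl)Cl)c(O)c2)c(O)c1 | intermediate
23 | 4-({4-[(3,4-diacetoxy-6-methoxy-2-methylbenzoyl)oxy]-2-hydroxy-6-methylbenzoyl}oxy)-2-hydroxy-6-methylbenzoic acid | COc1cc(OC(C)=O)c(OC(C)=O)c(C)c1C(=O)Oc1cc(C)c(C(=O)Oc2cc(C)c(C(=O)O)c(O)c2)c(O)c1 | intermediate
24 | 4-({4-[(3,4-dihydroxy-6-methoxy-2-methylbenzoyl)oxy]-2-hydroxy-6-methylbenzoyl}oxy)-2-hydroxy-6-methylbenzoic acid (CNP0222366.0) | COc1cc(O)c(O)c(C)c1C(=O)Oc1cc(C)c(C(=O)Oc2cc(C)c(C(=O)O)c(O)c2)c(O)c1 | target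

## Step count and least certain steps

Total step count: 15 (ring A branch steps 1–7, ring B/C branch steps 8–11, union and end game steps 12–15).
Longest linear sequence: 11 steps (steps 1–7, then 12–15).

**Step 13 (key step).** The most likely failure is slow cyclometalation. The aryl ester of ring B and the electron-poor trichloroethyl ester of ring C are weaker donors than a simple alkyl ester, so the reaction may stall after one oxygenation. Prolonged heating in CF3CO2H would then invite acyl exchange at the ring A acetates, acidolysis of a depside bond, or oxidation at C5 of ring A. Fallback: from 20, an ester-directed ortho C–H borylation ([Ir(OMe)(cod)]2, P[3,5-(CF3)2C6H3]3, B2pin2, octane/dioxane, 80 °C) would give the bis(boronate) F1 under non-acidic, non-oxidising conditions. Oxidation of both C–B bonds (KHSO5 as 2KHSO5·KHSO4·K2SO4, acetone/H2O, 0 °C) would then return the route at 22.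

**Step 4.** Formylation may partly take place at C6, between the two alkoxy groups, or be retarded by the flanking methyl group, giving a regioisomer mixture. Fallback: keep the carbon of 1 and introduce the oxygen instead.
- From 1, selective 4-O-benzylation (BnBr, NaHCO3, KI cat., MeCN, 60 °C) gives 4-(benzyloxy)-2-hydroxy-6-methylbenzaldehyde F2.
- Methylation (MeI, K2CO3, DMF) gives 4-(benzyloxy)-2-methoxy-6-methylbenzaldehyde F3.
- Bromination para to the methoxy group and next to the methyl group (NBS, MeCN, 0 °C) gives 4-(benzyloxy)-3-bromo-6-methoxy-2-methylbenzaldehyde F4.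
- Hydroxylation of the aryl bromide (Pd2(dba)3, 2-di-tert-butylphosphino-2′,4′,6′-triisopropylbiphenyl, KOH, dioxane/H2O, 100 °C) gives 4-(benzyloxy)-3-hydroxy-6-methoxy-2-methylbenzaldehyde F5.
- Benzylation (BnBr, K2CO3, DMF) rejoins the route at 7.

**Step 12.** The phenoxide of 18 may attack an acetate of 19 instead of the hindered acyl chloride, so that acetyl groups are scrambled between the partners. Fallback: from 11 and 18, activation under acidic conditions with (CF3CO)2O in toluene at rt. The mixed trifluoroacetic anhydride F6 ionises towards the acylium ion of the electron-rich acid and acylates the phenol without any phenoxide or nucleophilic catalyst present, returning the route at 20.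

**Step 15.** Solvolysis of a depside bond may accompany the removal of the acetates, in particular at the ring B carbonyl, whose ortho-hydroxyl can assist nucleophilic attack. The liberated catechol may also oxidise in the near-neutral aqueous medium. Fallback: invert the order and change the mechanism. From 22, acid-catalysed methanolysis (AcCl 0.3 equiv in MeOH/CH2Cl2, 0 °C to rt) would remove only the unhindered acetates, since all three remaining esters are 2,6-disubstituted benzoates and resist acid-catalysed acyl transfer. This gives the trichloroethyl ester of the target F7. Zn in AcOH/THF, a reducing and acidic medium that protects the catechol, then leads to 24.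

**Step 8.** The electron-poor alcohol 13 is a weak nucleophile and the acid carries an ortho methyl group, so esterification may remain incomplete even with removal of water. Fallback: from 16 and 13, carbodiimide coupling (EDC·HCl, DMAP, CH2Cl2) gives 2,2,2-trichloroethyl 4-(tert-butyldimethylsilyloxy)-2-methylbenzoate F8. Desilylation (KHF2, MeOH/THF) returns the route at 14.

## Further compounds

F1 | step 13 | 2,2,2-trichloroethyl ester of tridepside 20 bearing a 4,4,5,5-tetramethyl-1,3,2-dioxaborolan-2-yl group at C2 of ring B and at C2 of ring C | COc1cc(OC(C)=O)c(OC(C)=O)c(C)c1C(=O)Oc1cc(C)c(C(=O)Oc2cc(C)c(C(=O)OCC(Cl)(Cl)Cl)c(B3OC(C)(C)C(C)(C)O3)c2)c(B2OC(C)(C)C(C)(C)O2)c1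
F2 | step 4 | 4-(benzyloxy)-2-hydroxy-6-methylbenzaldehyde | Cc1cc(OCc2ccccc2)cc(O)c1C=O
F3 | step 4 | 4-(benzyloxy)-2-methoxy-6-methylbenzaldehyde | COc1cc(OCc2ccccc2)cc(C)c1C=O
F4 | step 4 | 4-(benzyloxy)-3-bromo-6-methoxy-2-methylbenzaldehyde | COc1cc(OCc2ccccc2)c(Br)c(C)c1C=O
F5 | step 4 | 4-(benzyloxy)-3-hydroxy-6-methoxy-2-methylbenzaldehyde | COc1cc(OCc2ccccc2)c(O)c(C)c1C=O
F6 | step 12 | 3,4-diacetoxy-6-methoxy-2-methylbenzoic trifluoroacetic anhydride | COc1cc(OC(C)=O)c(OC(C)=O)c(C)c1C(=O)OC(=O)C(F)(F)F
F7 | step 15 | 2,2,2-trichloroethyl 4-({4-[(3,4-dihydroxy-6-methoxy-2-methylbenzoyl)oxy]-2-hydroxy-6-methylbenzoyl}oxy)-2-hydroxy-6-methylbenzoate | COc1cc(O)c(O)c(C)c1C(=O)Oc1cc(C)c(C(=O)Oc2cc(C)c(C(=O)OCC(Cl)(Cl)Cl)c(O)c2)c(O)c1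
F8 | step 8 | 2,2,2-trichloroethyl 4-(tert-butyldimethylsilyloxy)-2-methylbenzoate | Cc1cc(O[Si](C)(C)C(C)(C)C)ccc1C(=O)OCC(Cl)(Cl)Cl
A1 | alternative 1 | tert-butyl 3-oxobutanoate (tert-butyl acetoacetate) | CC(=O)CC(=O)OC(C)(C)C
A2 | alternative 1 | ethyl (Z)-2-(benzyloxy)but-2-enoate | C/C=C(\OCc1ccccc1)C(=O)OCC
A3 | alternative 1 | tert-butyl 3-(benzyloxy)-2-methyl-4,6-dioxocyclohexane-1-carboxylate (mixture of diastereomers) | CC1C(OCc2ccccc2)C(=O)CC(=O)C1C(=O)OC(C)(C)C
A4 | alternative 2 | tert-butyl (E)-3-[2-isopropoxy-4-oxo-1-(trimethylsilyloxy)cyclobut-2-en-1-yl]but-2-enoate (racemic) | CC(C)OC1=CC(=O)C1(O[Si](C)(C)C)/C(C)=C/C(=O)OC(C)(C)C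
A5 | alternative 2 | tert-butyl 6-hydroxy-4-isopropoxy-2-methyl-3-(trimethylsilyloxy)benzoate | CC(C)Oc1cc(O)c(C(=O)OC(C)(C)C)c(C)c1O[Si](C)(C)C
A6 | alternative 3 | benzyl 4-(but-2-ynoyloxy)-2-(tert-butyldimethylsilyloxy)-6-methylbenzoate | CC#CC(=O)Oc1cc(C)c(C(=O)OCc2ccccc2)c(O[Si](C)(C)C(C)(C)C)c1
A7 | alternative 3 | 1-methoxy-1,3-bis(trimethylsilyloxy)buta-1,3-diene (ketene acetal isomer mixture) | C=C(O[Si](C)(C)C)C=C(OC)O[Si](C)(C)C
A8 | alternative 3 | benzyl 2-(tert-butyldimethylsilyloxy)-4-(2,4-dihydroxy-6-methylbenzoyloxy)-6-methylbenzoate | Cc1cc(O)cc(O)c1C(=O)Oc1cc(C)c(C(=O)OCc2ccccc2)c(O[Si](C)(C)C(C)(C)C)c1
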